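**Retrosynthetic overview**
1. The plan rests on the cyclopentane C2'–C3'–C4'–C5'–C6': C6' carries the isopropenyl group (C7') next to the unfunctionalised C5'H2, and the C1'H2 arm on C2' is cis to the C3' hydroxyl, so these two can be tied into a 1,3-dioxane.
2. Last disconnection: C1'–C4 of the trione ring, by reductive alkylation of the gem-diprenyl acylphloroglucinol trione 22 (phloroglucinol, acylation, dearomatising diprenylation) with β-hydroxy aldehyde 16.
3. 16 comes from the cis-fused acetonide 14, whose cyclopentane is closed at C5'–C6' by 5-exo radical cyclisation of iodide 13, terminated by loss of a methyl hydrogen that unveils the isopropenyl group.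
4. 13 comes from a Z-allylic alcohol (3-butyn-1-ol, ethyl chloroformate, methylcuprate) by Sharpless epoxidation and alkenylcopper opening at C2, which set C3' and C2'.
5. Ring order: oxirane (opened again), 1,3-dioxane template, cyclopentane (key step); the template is then removed and the six-membered trione ring is carried in from phloroglucinol.

Key step: step 10

Remark: the trione ring of 22, 23 and 24 is written as one enol tautomer; the tautomers equilibrate and count as one compound.

**Step 1**
Reactants: 1 but-3-yn-1-ol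
Product: 2 (but-3-yn-1-yloxy)(tert-butyl)dimethylsilane
Conditions: TBSCl, imidazole, CH2Cl2, 0 °C → rt
Reagents that add atoms: tert-butyldimethylsilyl chloride, CC(C)(C)[Si](C)(C)Cl
Why: Imidazole-promoted silylation masks the primary hydroxyl against the organometallic steps that follow.

**Step 2**
Reactants: 2 (but-3-yn-1-yloxy)(tert-butyl)dimethylsilane; 3 ethyl chloroformate
Product: 5 ethyl 5-[(tert-butyldimethylsilyl)oxy]pent-2-ynoate, via lithium acetylide 4 (not isolated)
Conditions: n-BuLi, THF, −78 °C; then 3, −78 → 0 °C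
Reagents that add atoms: none
Why: Deprotonation of the terminal alkyne and C-acylation of the lithium acetylide by the chloroformate should give the ynoate; this carbon becomes C1'.

**Step 3**
Reactants: 5 ethyl 5-[(tert-butyldimethylsilyl)oxy]pent-2-ynoate
Product: 6 ethyl (2Z)-5-[(tert-butyldimethylsilyl)oxy]-3-methylpent-2-enoate
Conditions: Me2CuLi (from MeLi and CuI), THF, −78 °C; AcOH quench at −78 °C
Reagents that add atoms: lithium dimethylcuprate, [Li+].C[Cu-]C (made from methyllithium, [Li]C, and CuI)
Why: Syn-carbocupration of the ynoate and cold protonation of the alkenylcuprate should place the chain and the ester cis (Z), the low temperature preventing allenoate equilibration that would erode the geometry.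

**Step 4**
Reactants: 6 ethyl (2Z)-5-[(tert-butyldimethylsilyl)oxy]-3-methylpent-2-enoate
Product: 7 (2Z)-5-[(tert-butyldimethylsilyl)oxy]-3-methylpent-2-en-1-ol
Conditions: i-Bu2AlH, CH2Cl2, −78 °C; aq. potassium sodium tartrate
Reagents that add atoms: none
Why: 1,2-Reduction of the ester by the aluminium hydride leaves the Z-alkene and the silyl ether untouched.

**Step 5**
Reactants: 7 (2Z)-5-[(tert-butyldimethylsilyl)oxy]-3-methylpent-2-en-1-ol
Product: 8 [(2S,3R)-3-{2-[(tert-butyldimethylsilyl)oxy]ethyl}-3-methyloxiran-2-yl]methanol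
Conditions: Ti(OiPr)4 (cat.), L-(+)-diethyl tartrate (cat.), t-BuOOH, 4 Å molecular sieves, CH2Cl2, −20 °C
Reagents that add atoms: tert-butyl hydroperoxide, CC(C)(C)OO
Why: Sharpless asymmetric epoxidation; with the L-(+)-tartrate the Z-allylic alcohol should be epoxidised on the face that gives the (2S,3R)-epoxide (the outcome known for nerol-type substrates), which fixes the C3' carbinol centre.

**Step 6**
Reactants: 8 [(2S,3R)-3-{2-[(tert-butyldimethylsilyl)oxy]ethyl}-3-methyloxiran-2-yl]methanol; 9 (2-methylprop-1-en-1-yl)magnesium bromide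
Product: 10 (2R,3R)-5-[(tert-butyldimethylsilyl)oxy]-3-methyl-2-(2-methylprop-1-en-1-yl)pentane-1,3-diol
Conditions: 9 (excess), CuI (cat.), THF, −40 → −10 °C; aq. NH4Cl; NaIO4 wash to cleave any 1,2-diol
Reagents that add atoms: none
Why: Copper-catalysed Grignard opening of the 2,3-epoxy alcohol by SN2 attack at the less substituted C2, anti to the epoxide oxygen, should set C2' by inversion while the tertiary C3'–O centre is retained.

**Step 7**
Reactants: 10 (2R,3R)-5-[(tert-butyldimethylsilyl)oxy]-3-methyl-2-(2-methylprop-1-en-1-yl)pentane-1,3-diol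
Product: 11 tert-butyl(dimethyl){2-[(4R,5R)-2,2,4-trimethyl-5-(2-methylprop-1-en-1-yl)-1,3-dioxan-4-yl]ethoxy}silane
Conditions: 2,2-dimethoxypropane, PPTS (cat.), CH2Cl2, rt
Reagents that add atoms: 2,2-dimethoxypropane, COC(C)(C)OC
Why: Acid-catalysed transketalisation ties the 1,3-diol into the six-membered acetonide, which holds the silyloxyethyl and alkenyl arms cis.

**Step 8**
Reactants: 11 tert-butyl(dimethyl){2-[(4R,5R)-2,2,4-trimethyl-5-(2-methylprop-1-en-1-yl)-1,3-dioxan-4-yl]ethoxy}silane
Product: 12 2-[(4R,5R)-2,2,4-trimethyl-5-(2-methylprop-1-en-1-yl)-1,3-dioxan-4-yl]ethan-1-ol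
Conditions: Bu4NF, THF, 0 °C → rt
Reagents that add atoms: none
Why: Fluoride-mediated desilylation frees the primary alcohol without touching the acetonide.

**Step 9**
Reactants: 12 2-[(4R,5R)-2,2,4-trimethyl-5-(2-methylprop-1-en-1-yl)-1,3-dioxan-4-yl]ethan-1-ol
Product: 13 (4R,5R)-4-(2-iodoethyl)-2,2,4-trimethyl-5-(2-methylprop-1-en-1-yl)-1,3-dioxane (iodoethyl and alkenyl cis)
Conditions: PPh3, I2, imidazole, CH2Cl2, 0 °C → rt, dark
Reagents that add atoms: iodine, [I][I]
Why: Appel-type iodination of the primary alcohol by SN2 under imidazole buffering spares the acetonide and the alkene.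

**Step 10**
Reactants: 13 (4R,5R)-4-(2-iodoethyl)-2,2,4-trimethyl-5-(2-methylprop-1-en-1-yl)-1,3-dioxane
Product: 14 (4aR,5R,7aR)-2,2,7a-trimethyl-5-(prop-1-en-2-yl)hexahydrocyclopenta[d][1,3]dioxine (cis-fused; isopropenyl on the convex face)
Conditions: Ph3Sn–Co(dmgH)2(py) (15 mol%; dmgH = dimethylglyoximate monoanion), iPr2NEt, MeCN, blue LEDs, rt, degassed
Reagents that add atoms: none
Why: Light splits the Co–Sn bond of the trivalent cobalt precatalyst into divalent cobalt and Ph3Sn•, which takes the iodine atom from 13; in later turnovers monovalent cobalt, regenerated when iPr2NEt deprotonates the hydridocobalt, displaces iodide by SN2 and light homolyses the alkylcobalt, so the primary C5' radical forms beside divalent cobalt either way. This radical adds 5-exo-trig to C6' of the trisubstituted alkene, which forms C5'–C6' and closes the cyclopentane, and divalent cobalt then abstracts a hydrogen atom from a methyl group of the tertiary C7' radical to leave the isopropenyl group. The closest known reaction type is the cobaloxime-catalysed, light-driven Heck-type cyclisation of unactivated primary alkyl iodides onto alkenes. The ring fusion can only be cis because the iodoethyl and alkenyl arms are cis on the dioxane. C6' is controlled by the chair-like transition state: allylic 1,3-strain with the cis-methyl of the alkene keeps C2'–H in the alkene plane, the radical arrives from the C3' side, and the CMe2 terminus ends on the convex face, trans to the C1'H2–O arm, as is usual for 4-substituted hexenyl radicals. The step needs hydrogen loss toward methyl and not toward the ring C6'–H; six exposed methyl hydrogens against one hindered methine hydrogen, and fast deprotonation of the hydridocobalt (which suppresses re-addition and alkene isomerisation), should secure this.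

**Step 11**
Reactants: 14 (4aR,5R,7aR)-2,2,7a-trimethyl-5-(prop-1-en-2-yl)hexahydrocyclopenta[d][1,3]dioxine
Product: 15 (1R,2R,3R)-2-(hydroxymethyl)-1-methyl-3-(prop-1-en-2-yl)cyclopentan-1-ol
Conditions: AcOH/H2O/THF, 40 °C
Reagents that add atoms: none
Why: Mild acid hydrolysis cleaves the acetonide; because the isopropenyl group is trans to both oxygen-bearing groups, acid-induced cyclic ether formation is not expected.

**Step 12**
Reactants: 15 (1R,2R,3R)-2-(hydroxymethyl)-1-methyl-3-(prop-1-en-2-yl)cyclopentan-1-ol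
Product: 16 (1S,2R,5R)-2-hydroxy-2-methyl-5-(prop-1-en-2-yl)cyclopentane-1-carbaldehyde
Conditions: TEMPO (cat.), PhI(OAc)2, CH2Cl2, rt; used without purification
Reagents that add atoms: none
Why: The oxoammonium oxidation is selective for the primary alcohol and stops at the aldehyde, the tertiary alcohol cannot be oxidised, and the near-neutral medium should avoid retro-aldol cleavage and epimerisation at C2' (whose trans arrangement is in any case the more stable).

**Step 13**
Reactants: 17 phloroglucinol; 18 2-methylpropanoyl chloride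
Product: 19 2-methyl-1-(2,4,6-trihydroxyphenyl)propan-1-one
Conditions: AlCl3, PhNO2, rt → 60 °C; aq. HCl
Reagents that add atoms: none
Why: Friedel–Crafts C-acylation of the electron-rich arene stops at the mono-ketone because the acyl group deactivates the ring.

**Step 14**
Reactants: 19 2-methyl-1-(2,4,6-trihydroxyphenyl)propan-1-one; 20 1-bromo-3-methylbut-2-ene
Product: 22 3,5-dihydroxy-6,6-bis(3-methylbut-2-en-1-yl)-2-(2-methylpropanoyl)cyclohexa-2,4-dien-1-one, via monoprenyl ketone 21 (not isolated)
Conditions: NaOMe, 20 (2 equiv), MeOH, 0 °C → rt; chromatographic separation from the aromatic 3,5-diprenyl isomer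
Reagents that add atoms: none
Why: Base-mediated C-prenylation of the phloroglucinol anion in methanol; a useful part of the second alkylation should take place at the already prenylated carbon and dearomatise the ring (alkylative dearomatisation), leaving C4–H as the only nucleophilic carbon.

**Step 15**
Reactants: 16 (1S,2R,5R)-2-hydroxy-2-methyl-5-(prop-1-en-2-yl)cyclopentane-1-carbaldehyde; 22 3,5-dihydroxy-6,6-bis(3-methylbut-2-en-1-yl)-2-(2-methylpropanoyl)cyclohexa-2,4-dien-1-one
Product: 24 3,5-dihydroxy-4-{[(1S,2R,5R)-2-hydroxy-2-methyl-5-(prop-1-en-2-yl)cyclopentyl]methyl}-6,6-bis(3-methylbut-2-en-1-yl)-2-(2-methylpropanoyl)cyclohexa-2,4-dien-1-one (CNP0290578.2), via alkylidene trione 23 (not isolated)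
Conditions: L-proline (cat.), Hantzsch ester (diethyl 2,6-dimethyl-1,4-dihydropyridine-3,5-dicarboxylate), CH2Cl2, rt
Reagents that add atoms: none
Why: Three-component organocatalytic reductive alkylation: Knoevenagel condensation of the acidic C4–H of the trione with the aldehyde gives the alkylidene trione, which is reduced at once by conjugate hydride transfer from the Hantzsch ester, so C1'–C4 is formed without touching the three stereocentres.

**Compound list**
1 | but-3-yn-1-ol | C#CCCO | starting material
2 | (but-3-yn-1-yloxy)(tert-butyl)dimethylsilane | C#CCCO[Si](C)(C)C(C)(C)C | intermediate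
3 | ethyl chloroformate | CCOC(=O)Cl | starting material
4 | lithium acetylide of 2 (not isolated) | [Li]C#CCCO[Si](C)(C)C(C)(C)C | intermediate
5 | ethyl 5-[(tert-butyldimethylsilyl)oxy]pent-2-ynoate | CCOC(=O)C#CCCO[Si](C)(C)C(C)(C)C | intermediate
6 | ethyl (2Z)-5-[(tert-butyldimethylsilyl)oxy]-3-methylpent-2-enoate | CCOC(=O)/C=C(/C)CCO[Si](C)(C)C(C)(C)C | intermediate
7 | (2Z)-5-[(tert-butyldimethylsilyl)oxy]-3-methylpent-2-en-1-ol | OC/C=C(/C)CCO[Si](C)(C)C(C)(C)C | intermediate
8 | [(2S,3R)-3-{2-[(tert-butyldimethylsilyl)oxy]ethyl}-3-methyloxiran-2-yl]methanol | OC[C@@H]1O[C@]1(C)CCO[Si](C)(C)C(C)(C)C | intermediate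
9 | (2-methylprop-1-en-1-yl)magnesium bromide | CC(C)=C[Mg]Br | starting material
10 | (2R,3R)-5-[(tert-butyldimethylsilyl)oxy]-3-methyl-2-(2-methylprop-1-en-1-yl)pentane-1,3-diol | OC[C@@H](C=C(C)C)[C@](C)(O)CCO[Si](C)(C)C(C)(C)C | intermediate
11 | tert-butyl(dimethyl){2-[(4R,5R)-2,2,4-trimethyl-5-(2-methylprop-1-en-1-yl)-1,3-dioxan-4-yl]ethoxy}silane | CC(C)(C)[Si](C)(C)OCC[C@@]1(C)OC(C)(C)OC[C@H]1C=C(C)C | intermediate
12 | 2-[(4R,5R)-2,2,4-trimethyl-5-(2-methylprop-1-en-1-yl)-1,3-dioxan-4-yl]ethan-1-ol | OCC[C@@]1(C)OC(C)(C)OC[C@H]1C=C(C)C | intermediate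
13 | (4R,5R)-4-(2-iodoethyl)-2,2,4-trimethyl-5-(2-methylprop-1-en-1-yl)-1,3-dioxane | ICC[C@@]1(C)OC(C)(C)OC[C@H]1C=C(C)C | intermediate
14 | (4aR,5R,7aR)-2,2,7a-trimethyl-5-(prop-1-en-2-yl)hexahydrocyclopenta[d][1,3]dioxine | C=C(C)[C@@H]1CC[C@@]2(C)OC(C)(C)OC[C@@H]12 | intermediate
15 | (1R,2R,3R)-2-(hydroxymethyl)-1-methyl-3-(prop-1-en-2-yl)cyclopentan-1-ol | C=C(C)[C@@H]1CC[C@@](C)(O)[C@H]1CO | intermediate
16 | (1S,2R,5R)-2-hydroxy-2-methyl-5-(prop-1-en-2-yl)cyclopentane-1-carbaldehyde | C=C(C)[C@@H]1CC[C@@](C)(O)[C@H]1C=O | intermediate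
17 | phloroglucinol | Oc1cc(O)cc(O)c1 | starting material
18 | 2-methylpropanoyl chloride | CC(C)C(=O)Cl | starting material
19 | 2-methyl-1-(2,4,6-trihydroxyphenyl)propan-1-one | CC(C)C(=O)c1c(O)cc(O)cc1O | intermediate
20 | 1-bromo-3-methylbut-2-ene | CC(C)=CCBr | starting material
21 | 2-methyl-1-[2,4,6-trihydroxy-3-(3-methylbut-2-en-1-yl)phenyl]propan-1-one (not isolated) | CC(C)C(=O)c1c(O)cc(O)c(CC=C(C)C)c1O | intermediate
22 | 3,5-dihydroxy-6,6-bis(3-methylbut-2-en-1-yl)-2-(2-methylpropanoyl)cyclohexa-2,4-dien-1-one | CC(C)C(=O)C1=C(O)C=C(O)C(CC=C(C)C)(CC=C(C)C)C1=O | intermediate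
23 | Knoevenagel alkylidene trione from 16 and 22, exocyclic alkene geometry immaterial (not isolated) | CC(C)C(=O)C1=C(O)C(=C[C@H]2[C@H](C(C)=C)CC[C@@]2(C)O)C(=O)C(CC=C(C)C)(CC=C(C)C)C1=O | intermediate
24 | 3,5-dihydroxy-4-{[(1S,2R,5R)-2-hydroxy-2-methyl-5-(prop-1-en-2-yl)cyclopentyl]methyl}-6,6-bis(3-methylbut-2-en-1-yl)-2-(2-methylpropanoyl)cyclohexa-2,4-dien-1-one | C=C(C)[C@@H]1CC[C@@](C)(O)[C@H]1CC1=C(O)C(CC=C(C)C)(CC=C(C)C)C(=O)C(C(=O)C(C)C)=C1O | target

**Step count and risks**
Total steps: 15. Longest linear sequence: 13 (steps 1–12, then step 15); steps 13–14 form the two-step branch to the core.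

Steps most likely to fail:

1. Step 10. The tertiary C7' radical may lose hydrogen toward the ring methine (isopropylidene isomer), the hydridocobalt may isomerise the new alkene, or the C5' radical may be reduced before it cyclises. The fallback sets out from alcohol 12. Dess–Martin periodinane (NaHCO3, CH2Cl2) should give 2-[(4R,5R)-2,2,4-trimethyl-5-(2-methylprop-1-en-1-yl)-1,3-dioxan-4-yl]acetaldehyde F1. Me2AlCl (CH2Cl2, −78 °C) should then promote an intramolecular carbonyl-ene reaction in which C5' bonds to C6' while a methyl hydrogen passes to oxygen, so the same ring is closed and the isopropenyl group is delivered by the pericyclic mechanism itself, giving the bicyclic isopropenyl cyclopentanol F2. NaH, CS2 and MeI convert it into the xanthate F3, and Barton–McCombie deoxygenation (Bu3SnH, AIBN, PhMe, 80 °C, high stannane concentration to outrun rearrangement of the homoallylic radical) removes the C5' oxygen and returns to 14.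

2. Step 15. Retro-aldol ring opening or β-elimination of the β-hydroxy aldehyde under amine catalysis may outpace a slow Knoevenagel condensation at the hindered α-branched carbonyl, or a second molecule of 22 may add to the alkylidene. The fallback sets out from diol 15. Et3SiOTf and 2,6-lutidine should give the bis(triethylsilyl) ether of 15 F4. Swern conditions ((COCl)2, DMSO, then Et3N, −78 → −30 °C) oxidise the primary silyl ether directly to the tertiary triethylsilyl ether of aldehyde 16 F5, which cannot undergo retro-aldol cleavage. The same reductive alkylation with 22 (Hantzsch ester, L-proline) then passes through the triethylsilyl ether of alkylidene trione 23 F6 to the triethylsilyl ether of the target F7, and HF·pyridine (THF, 0 °C) frees the tertiary alcohol and arrives at 24.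

3. Step 6. SN2 attack of the β,β-disubstituted alkenylcopper at C2, next to the fully substituted C3, may be slow enough that magnesium halide opens the epoxide at the tertiary carbon (halohydrin or semipinacol shift) or that regioselectivity erodes. The fallback sets out from epoxide 8. The less hindered CH2=CHMgBr with CuI (cat.) should give (2R,3R)-5-[(tert-butyldimethylsilyl)oxy]-2-ethenyl-3-methylpentane-1,3-diol F8. 2,2-Dimethoxypropane and PPTS give tert-butyl{2-[(4R,5R)-5-ethenyl-2,2,4-trimethyl-1,3-dioxan-4-yl]ethoxy}dimethylsilane F9. Cross-metathesis with 2-methylbut-2-ene (second-generation Grubbs catalyst, RuCl2(H2IMes)(PCy3)(=CHPh), 40 °C) then builds the trisubstituted alkene and comes back to the route at 11.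

**Further compounds**
F1 | step 10 | 2-[(4R,5R)-2,2,4-trimethyl-5-(2-methylprop-1-en-1-yl)-1,3-dioxan-4-yl]acetaldehyde | O=CC[C@@]1(C)OC(C)(C)OC[C@H]1C=C(C)C
F2 | step 10 | (4aR,5R,7aR)-2,2,7a-trimethyl-5-(prop-1-en-2-yl)hexahydrocyclopenta[d][1,3]dioxin-6-ol, C6 configuration left open | C=C(C)[C@@H]1C(O)C[C@@]2(C)OC(C)(C)OC[C@@H]12
F3 | step 10 | O-[(4aR,5R,7aR)-2,2,7a-trimethyl-5-(prop-1-en-2-yl)hexahydrocyclopenta[d][1,3]dioxin-6-yl] S-methyl carbonodithioate | C=C(C)[C@@H]1C(OC(=S)SC)C[C@@]2(C)OC(C)(C)OC[C@@H]12
F4 | step 15 | bis(triethylsilyl) ether of diol 15 | C=C(C)[C@@H]1CC[C@@](C)(O[Si](CC)(CC)CC)[C@H]1CO[Si](CC)(CC)CC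
F5 | step 15 | tertiary triethylsilyl ether of aldehyde 16 | C=C(C)[C@@H]1CC[C@@](C)(O[Si](CC)(CC)CC)[C@H]1C=O
F6 | step 15 | triethylsilyl ether of alkylidene trione 23, not isolated | CC(C)C(=O)C1=C(O)C(=C[C@H]2[C@H](C(C)=C)CC[C@@]2(C)O[Si](CC)(CC)CC)C(=O)C(CC=C(C)C)(CC=C(C)C)C1=O
F7 | step 15 | tertiary triethylsilyl ether of target 24 | C=C(C)[C@@H]1CC[C@@](C)(O[Si](CC)(CC)CC)[C@H]1CC1=C(O)C(CC=C(C)C)(CC=C(C)C)C(=O)C(C(=O)C(C)C)=C1O
F8 | step 6 | (2R,3R)-5-[(tert-butyldimethylsilyl)oxy]-2-ethenyl-3-methylpentane-1,3-diol | OC[C@@H](C=C)[C@](C)(O)CCO[Si](C)(C)C(C)(C)C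
F9 | step 6 | tert-butyl{2-[(4R,5R)-5-ethenyl-2,2,4-trimethyl-1,3-dioxan-4-yl]ethoxy}dimethylsilane | CC(C)(C)[Si](C)(C)OCC[C@@]1(C)OC(C)(C)OC[C@H]1C=C
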